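Chromene numbering is used throughout: O1, C2 (CMe2), C3=C4, C4a, C5, C6, C7, C8, C8a. C1' is the ketone carbon of the side chain.

## Analysis of the target

Flemistrictin D (20) is a 2,2-dimethyl-2H-chromene whose benzene ring (ring A) is fully substituted. The pyran is fused at C4a/C8a, C5 and C8 carry hydroxyls, C7 a methoxyl and C6 a 3-phenylpropanoyl chain. There is no stereocentre, so the problem is purely one of regiochemistry on a hexasubstituted arene. Four oxygens of three kinds (ring ether O1, two phenols, one methyl ether) must each be placed without ambiguity, and the acyl group must sit between the free C5 hydroxyl and the C7 methoxyl. The sensitive groups are the C5/C8 para-hydroquinone, which air-oxidises to the quinone, and the C3=C4 alkene, an electron-rich styrene that excludes catalytic hydrogenation and strong acid. The ketone is chelated to the C5 hydroxyl and has an enolisable methylene. The strategy rests on the ortho pair C5–OH/C6–C(=O): an ortho-hydroxyaryl ketone is the reduced and hydrolysed form of a 3-substituted 1,2-benzisoxazole, which holds the carbonyl as C=N and the phenol oxygen as the ring oxygen bonded to nitrogen. That ring is the [3+2] adduct of a C5–C6 aryne and a nitrile oxide, so C6–C1' and C5–O can be made in one operation, with the C7 methoxyl beside the aryne fixing the orientation.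

## Retrosynthetic reasoning

**20 to 19 (redox only).** The hydroquinone is the most fragile function, so it is uncovered last. Its quinone 19 is the direct precursor, and a mild two-electron reduction is all the forward step has to do.

**19 to 18 (C8–O).** In 18 the only ring carbon that still bears hydrogen is C8, and it lies para to the C5 phenol. The C8–O bond is therefore cut, and the forward step is a para-selective phenol-to-quinone oxidation by a nitroxyl radical. Placing this oxygen late keeps an oxidation-prone hydroquinone out of all organometallic and aryne steps. The ortho positions of the phenol are blocked, so no ortho-quinone can form.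

**18 to 16 (via 17).** The chelated hydroxy ketone is traced back to the benzisoxazole 16. The C=O becomes C=N and the phenol O–H becomes O–N. The forward reaction has to cleave the N–O bond reductively without touching C3=C4, which excludes hydrogenation, and then hydrolyse the N–H ketimine 17 under acid mild enough for the chromene.

**16 to 10 and 13 (via 14 and 15; key disconnection).** Both bonds of the isoxazole to ring A, C6–C1' and C5–O, are cut together. This gives the C5–C6 aryne 14, released from the silyl triflate 10, and the nitrile oxide 15, released from the chlorooxime 13. The cut is made here because it creates the hardest relationship of the target, acyl carbon between oxygen-bearing C5 and methoxy-bearing C7, in one step. The orientation is dictated by a substituent already in place. The forward step needs the dipole oxygen on C5, and it needs the aryne to be trapped faster than the dipole dimerises or adds to C3=C4.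

**10 to 3 (via 9, 8 and 4, with 5–7 in the flask).** The ortho-silyl triflate is the standard fluoride-triggered aryne precursor. Its C6–Si bond is cut back to a C6–H that lies between the C5 oxygen and the C7 methoxyl. The C5 phenol of 3, converted to the secondary carbamate 4, directs metalation to exactly that carbon. The same oxygen then becomes the triflate leaving group after carbamate removal. The C5 oxygen of 3 is thus used twice, as director and as leaving group, and is finally replaced by the dipole oxygen.

**3 to 1 and 2.** The pyran ring is cut at C4–C4a and O1–C2. The forward reaction is a one-step condensation and electrocyclisation of the symmetric resorcinol 1 with the enal 2. It sets O1, the C5 hydroxyl, the C7 methoxyl and the alkene at once, provided the carbon between the two hydroxyls reacts.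

**13 to 12 to 11.** The chlorooxime is cut at C–Cl and then at C=N, back to the aldehyde 11. The forward steps are oximation and chlorination of the oxime carbon.

## Alternatives that were turned down

**Alternative 1: ring A by polyketide-type Claisen cyclisation.**
- Disconnection: ring A is cut at C5–C6, so the acylphloroglucinol A1, 3-phenyl-1-(2,4,6-trihydroxyphenyl)propan-1-one, comes from the open-chain triketo ester A3, methyl 3,5,7-trioxo-9-phenylnonanoate, stored as the pyranone A2, 4-hydroxy-6-(2-oxo-4-phenylbutyl)-2H-pyran-2-one.
- Forward key step: a chelating magnesium alkoxide in its parent alcohol opens the lactone of A2 to the polyenolate of A3. The methylene between the two ketones remote from the ester attacks the ester carbonyl, and aromatisation gives A1.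
- For: the folding mirrors the biosynthesis. The acyl group is flanked by two oxygens by construction, so its position needs no control. On that point it is stronger than the aryne route, whose orientation rests on an electronic bias.
- Against: A1 is symmetric and under-functionalised. One of its three hydroxyls must become O1, one the methyl ether and one stay free. The pyran and the C8 oxygen are both missing. After A1 the route still needs chromenylation with a choice between chelated and free hydroxyl, O-methylation of one of two ortho hydroxyls, and C8 oxidation. Each of these raises its own regiochemical question. The folding also competes with the aldol mode that leads to a resorcylic ester. A1 is in any case reachable in one step by acylating the parent triphenol, so the key step is spent on the easiest part of the molecule.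
- Comparison: the chosen route fixes the O1/O5/O7 differentiation in its first step and uses its key step for the difficult acyl placement.

**Alternative 2: ring A by ring expansion of a squarate-derived cyclobutenone.**
- Disconnection: ring A is cut at C4a–C5, back to A5, 4-(2,2-dimethyl-3,4-dihydro-2H-pyran-6-yl)-4-hydroxy-3-methoxycyclobut-2-en-1-one.
- Forward key step: heating opens the four-membered ring to a dienylketene. The ketene carbon closes onto the β-carbon of the enol ether, and tautomerisation gives the chromane hydroquinone A4, 7-methoxy-2,2-dimethylchromane-5,8-diol.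
- For: O1, the C5 and C8 hydroxyls and the C7 methoxyl appear in one step with no regiochemical doubt. The C8 oxygen is present from the start. Here it is stronger than the chosen route, which needs a late oxidation of a chelated phenol.
- Against: A4 is a chromane, so C3=C4 must be introduced by dehydrogenation next to a hydroquinone that any such oxidant attacks first. This forces protection and deprotection. The C6 acyl group is also absent and must be added by Friedel–Crafts or Fries chemistry on an air- and acid-sensitive ring. A5 itself needs a mono-methoxy cyclobutenedione and a metalated dihydropyran.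
- Comparison: the two defining features of the target, the acyl group and the alkene, are both installed after the key step, over more steps. The chosen route has the alkene from step 1 and adds acyl carbon and adjacent oxygen together.

**Alternative 3: pyran closure at O1–C8a on a quinone.**
- Disconnection: O1–C8a is cut at the quinone oxidation level, so A6, 7-methoxy-2,2-dimethyl-6-(3-phenylpropanoyl)-2H-chromene-5,8-dione (identical with 19), comes from A7, 2-[(Z)-3-hydroxy-3-methylbut-1-enyl]-3,5-dimethoxy-6-(3-phenylpropanoyl)-1,4-benzoquinone.
- Forward key step: the tertiary alkoxide of A7 adds to the methoxy-bearing C8a and methoxide leaves (addition–elimination on a vinylogous ester). This closes the pyran with its alkene already present.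
- For: acyl group and quinone oxidation level are in place, and A6 is one reduction from 20. No late oxidation is needed, which is a real advantage over the chosen route.
- Against: all difficulty moves into A7. It is a fully substituted acylquinone, so the same hexasubstituted-arene problem returns. It also needs a Z-alkene, which means an alkyne semi-reduction in the presence of, or before unveiling, a reducible quinone. A hindered tertiary alkoxide is a poor nucleophile and a strong base towards an enolisable, doubly activated ketone. It can also add reversibly to the C5 carbonyl.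
- Comparison: the chromene ring forms in one step from 1 and 2 and does not merit a key step. The chosen route reaches the same quinone 19 by a shorter path.

Key step: step 7

Assumption (chemistry): in step 1 the carbon of 1 between the two hydroxyls (para to the methoxyl) is taken to react preferentially, as is usual for 5-substituted resorcinols. The product of attack at the other activated carbon would be removed by chromatography, and a regiochemically fixed fallback is given.

## Route

Step 1
Reactants: 1 5-methoxybenzene-1,3-diol; 2 3-methylbut-2-enal
Product: 3 7-methoxy-2,2-dimethyl-2H-chromen-5-ol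
Conditions: ethylenediammonium diacetate (10 mol %), toluene, reflux; 2 in slight deficit
Reagents that add atoms: none
Why: Amine-salt-catalysed Knoevenagel-type condensation at the ring carbon between the two hydroxyls, loss of water to an ortho-quinone methide and oxa-6π electrocyclisation (formal [3+3] chromenylation); either hydroxyl closes to the same product, and a deficit of 2 limits double annulation.

Step 2
Reactants: 3 7-methoxy-2,2-dimethyl-2H-chromen-5-ol
Product: 4 7-methoxy-2,2-dimethyl-2H-chromen-5-yl N-(propan-2-yl)carbamate
Conditions: i-PrNCO, Et3N (cat.), CH2Cl2, rt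
Reagents that add atoms: isopropyl isocyanate, CC(C)N=C=O
Why: Base-catalysed addition of the phenol to the isocyanate gives the secondary O-aryl carbamate, a strong directing group that can later be removed under mild base.

Step 3
Reactants: 4 7-methoxy-2,2-dimethyl-2H-chromen-5-yl N-(propan-2-yl)carbamate
Product: 8 7-methoxy-2,2-dimethyl-6-(trimethylsilyl)-2H-chromen-5-yl N-(propan-2-yl)carbamate, via N-silyl carbamate 5 (not isolated), via C6-lithio carbamate 6 (not isolated), via N-silyl C6-silyl carbamate 7 (not isolated)
Conditions: TBSOTf, TMEDA, Et2O, 0 °C to rt; then n-BuLi, TMEDA, −78 °C; then TMSCl, −78 °C to rt; aq NH4Cl work-up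
Reagents that add atoms: chlorotrimethylsilane, C[Si](C)(C)Cl
Why: In-flask N-silylation turns the N–H carbamate into a tertiary one fit for directed ortho-metalation; C6–H is the only ortho position and is flanked by carbamate and methoxyl, so lithiation should occur there at −78 °C and TMSCl should trap the anion before anionic ortho-Fries migration; the mild aqueous work-up removes the N-silyl group without protodesilylating the electron-rich arylsilane.

Step 4
Reactants: 8 7-methoxy-2,2-dimethyl-6-(trimethylsilyl)-2H-chromen-5-yl N-(propan-2-yl)carbamate
Product: 10 7-methoxy-2,2-dimethyl-6-(trimethylsilyl)-2H-chromen-5-yl trifluoromethanesulfonate, via C6-silyl phenol 9 (not isolated)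
Conditions: DBU, Et2NH, MeCN, 40 °C; then PhNTf2, rt
Reagents that add atoms: N-phenylbis(trifluoromethanesulfonimide), O=S(=O)(N(c1ccccc1)S(=O)(=O)C(F)(F)F)C(F)(F)F
Why: DBU removes the carbamate N–H and the phenoxide is expelled with isopropyl isocyanate (E1cB), which diethylamine captures as a urea; the hindered phenoxide is then O-sulfonylated by PhNTf2 in the same flask, under base throughout so that the C–Si bond is not exposed to acid.

Step 5
Reactants: 11 3-phenylpropanal
Product: 12 3-phenylpropanal oxime (E/Z mixture)
Conditions: NH2OH·HCl, Na2CO3, EtOH/H2O, rt
Reagents that add atoms: hydroxylamine hydrochloride, NO.Cl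
Why: Condensation of an aldehyde with hydroxylamine; the oxime geometry is of no consequence because it disappears at the nitrile oxide stage.

Step 6
Reactants: 12 3-phenylpropanal oxime
Product: 13 (Z)-N-hydroxy-3-phenylpropanimidoyl chloride
Conditions: NCS, DMF, 0 °C to rt; used promptly
Reagents that add atoms: N-chlorosuccinimide, O=C1CCC(=O)N1Cl
Why: Chlorination of the aldoxime carbon by NCS is the standard preparation of hydroximoyl chlorides; aliphatic members are of limited stability, so the material should be carried straight into step 7.

Step 7
Reactants: 10 7-methoxy-2,2-dimethyl-6-(trimethylsilyl)-2H-chromen-5-yl trifluoromethanesulfonate; 13 (Z)-N-hydroxy-3-phenylpropanimidoyl chloride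
Product: 16 chromene-fused 3-(2-phenylethyl)-1,2-benzisoxazole (isoxazole fused across C5–C6 of 7-methoxy-2,2-dimethyl-2H-chromene; ring oxygen on C5; ring carbon bearing the 2-phenylethyl group on C6), via C5–C6 aryne 14 (not isolated), via 3-phenylpropanenitrile oxide 15 (not isolated)
Conditions: CsF (4 equiv), MeCN, rt; 13 (2 equiv) in MeCN added by syringe pump over several hours
Reagents that add atoms: none
Why: Fluoride attacks silicon in 10 and triflate departs to give aryne 14, while fluoride acting as base removes HCl from 13 to give nitrile oxide 15. The two combine in a concerted, asynchronous 1,3-dipolar cycloaddition, the known aryne–nitrile oxide route from ortho-silylaryl triflates and chlorooximes to 3-substituted 1,2-benzisoxazoles. The isoxazole ring closes intermolecularly, with C5–O and C6–C1' formed in the same step, and no stereocentre is created. The selectivity needed is oxygen on C5 and carbon on C6: the C7 methoxyl withdraws inductively and distorts the aryne so that C5, the distal carbon, is the flatter and more electrophilic end, and the nucleophilic oxygen terminus of the dipole should bond there first. Both aryne carbons have a substituted neighbour (C4a beside C5, the methoxyl-bearing C7 beside C6), so steric effects roughly cancel and the electronic bias should decide. Sparingly soluble CsF releases the aryne slowly and slow addition of 13 keeps the dipole concentration low, which suppresses furoxan formation. The strained aryne should outcompete the C3=C4 alkene, which is cis-disubstituted and shielded by the quaternary C2, as dipolarophile.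

Step 8
Reactants: 16 chromene-fused 3-(2-phenylethyl)-1,2-benzisoxazole
Product: 18 1-(5-hydroxy-7-methoxy-2,2-dimethyl-2H-chromen-6-yl)-3-phenylpropan-1-one, via N–H ketimine 17 (not isolated)
Conditions: Mo(CO)6, MeCN/H2O, 80 °C; then 1 M HCl, THF, rt
Reagents that add atoms: water, O
Why: Zerovalent molybdenum in Mo(CO)6 cleaves the weak N–O bond reductively, as it does for isoxazoles, to give the hydrogen-bonded ortho-hydroxyaryl ketimine 17; dilute acid hydrolyses it to the chelated ketone. No hydrogenation catalyst or hydride is involved, so C3=C4 should survive, and the acid is dilute enough for the chromene.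

Step 9
Reactants: 18 1-(5-hydroxy-7-methoxy-2,2-dimethyl-2H-chromen-6-yl)-3-phenylpropan-1-one
Product: 19 7-methoxy-2,2-dimethyl-6-(3-phenylpropanoyl)-2H-chromene-5,8-dione
Conditions: (KSO3)2NO (2.5 equiv), KH2PO4 buffer, acetone/H2O, 0 °C to rt
Reagents that add atoms: potassium nitrosodisulfonate, [K+].[K+].[O]N(S(=O)(=O)[O-])S(=O)(=O)[O-]
Why: Teuber oxidation: one equivalent of the nitroxyl radical removes the phenolic hydrogen, a second couples through oxygen at C8 (the only ring carbon bearing hydrogen, para to the phenoxyl oxygen), and loss of imidodisulfonate gives the para-quinone. Both ortho positions are carbon-substituted, so no ortho-quinone can form, and the near-neutral buffer protects the chromene.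

Step 10
Reactants: 19 7-methoxy-2,2-dimethyl-6-(3-phenylpropanoyl)-2H-chromene-5,8-dione
Product: 20 flemistrictin D, 1-(5,8-dihydroxy-7-methoxy-2,2-dimethyl-2H-chromen-6-yl)-3-phenylpropan-1-one
Conditions: Na2S2O4, EtOAc/H2O, rt, under argon; crude 19 used directly
Reagents that add atoms: none
Why: Two-electron reduction of a quinone to its hydroquinone by dithionite in a two-phase system; ketone, alkene and methyl ether are inert to it, and work-up under inert gas guards the product against re-oxidation.

## Compound list

1 | 5-methoxybenzene-1,3-diol | COc1cc(O)cc(O)c1 | starting material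
2 | 3-methylbut-2-enal | CC(C)=CC=O | starting material
3 | 7-methoxy-2,2-dimethyl-2H-chromen-5-ol | COc1cc(O)c2C=CC(C)(C)Oc2c1 | intermediate
4 | 7-methoxy-2,2-dimethyl-2H-chromen-5-yl N-(propan-2-yl)carbamate | COc1cc(OC(=O)NC(C)C)c2C=CC(C)(C)Oc2c1 | intermediate
5 | 7-methoxy-2,2-dimethyl-2H-chromen-5-yl N-(tert-butyldimethylsilyl)-N-(propan-2-yl)carbamate | COc1cc(OC(=O)N(C(C)C)[Si](C)(C)C(C)(C)C)c2C=CC(C)(C)Oc2c1 | intermediate
6 | [5-{[(tert-butyldimethylsilyl)(propan-2-yl)carbamoyl]oxy}-7-methoxy-2,2-dimethyl-2H-chromen-6-yl]lithium | [Li]c1c(OC)cc2OC(C)(C)C=Cc2c1OC(=O)N(C(C)C)[Si](C)(C)C(C)(C)C | intermediate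
7 | 7-methoxy-2,2-dimethyl-6-(trimethylsilyl)-2H-chromen-5-yl N-(tert-butyldimethylsilyl)-N-(propan-2-yl)carbamate | COc1cc2OC(C)(C)C=Cc2c(OC(=O)N(C(C)C)[Si](C)(C)C(C)(C)C)c1[Si](C)(C)C | intermediate
8 | 7-methoxy-2,2-dimethyl-6-(trimethylsilyl)-2H-chromen-5-yl N-(propan-2-yl)carbamate | COc1cc2OC(C)(C)C=Cc2c(OC(=O)NC(C)C)c1[Si](C)(C)C | intermediate
9 | 7-methoxy-2,2-dimethyl-6-(trimethylsilyl)-2H-chromen-5-ol | COc1cc2OC(C)(C)C=Cc2c(O)c1[Si](C)(C)C | intermediate
10 | 7-methoxy-2,2-dimethyl-6-(trimethylsilyl)-2H-chromen-5-yl trifluoromethanesulfonate | COc1cc2OC(C)(C)C=Cc2c(OS(=O)(=O)C(F)(F)F)c1[Si](C)(C)C | intermediate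
11 | 3-phenylpropanal | O=CCCc1ccccc1 | starting material
12 | 3-phenylpropanal oxime (E/Z mixture) | ON=CCCc1ccccc1 | intermediate
13 | (Z)-N-hydroxy-3-phenylpropanimidoyl chloride | O/N=C(\Cl)CCc1ccccc1 | intermediate
14 | 7-methoxy-2,2-dimethyl-5,6-didehydro-2H-chromene (C5–C6 aryne) | COC1=CC2=C(C=CC(C)(C)O2)C#C1 | intermediate
15 | 3-phenylpropanenitrile oxide | [O-][N+]#CCCc1ccccc1 | intermediate
16 | chromene-fused 3-(2-phenylethyl)-1,2-benzisoxazole (isoxazole across C5–C6 of 7-methoxy-2,2-dimethyl-2H-chromene; O on C5, C on C6) | COc1cc2OC(C)(C)C=Cc2c2onc(CCc3ccccc3)c12 | intermediate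
17 | 6-(1-imino-3-phenylpropyl)-7-methoxy-2,2-dimethyl-2H-chromen-5-ol | COc1cc2OC(C)(C)C=Cc2c(O)c1C(=N)CCc1ccccc1 | intermediate
18 | 1-(5-hydroxy-7-methoxy-2,2-dimethyl-2H-chromen-6-yl)-3-phenylpropan-1-one | COc1cc2OC(C)(C)C=Cc2c(O)c1C(=O)CCc1ccccc1 | intermediate
19 | 7-methoxy-2,2-dimethyl-6-(3-phenylpropanoyl)-2H-chromene-5,8-dione | COC1=C(C(=O)CCc2ccccc2)C(=O)C2=C(OC(C)(C)C=C2)C1=O | intermediate
20 | flemistrictin D, 1-(5,8-dihydroxy-7-methoxy-2,2-dimethyl-2H-chromen-6-yl)-3-phenylpropan-1-one | COc1c(O)c2c(c(O)c1C(=O)CCc1ccccc1)C=CC(C)(C)O2 | target

## Step count and least certain steps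

Total: 10 steps. Longest linear sequence: 8 steps (steps 1, 2, 3, 4, 7, 8, 9, 10, from 1). Steps 5 and 6 form the two-step side branch to 13.

**Step 7 (key step).** What may go wrong:
- reversed orientation of the dipole on the aryne, since the carbon terminus with its phenethyl chain must settle beside the C7 methoxyl;
- dimerisation of the nitrile oxide before it meets the aryne;
- protonation of the aryl anion by the HF released from 13, which removes silicon without forming the aryne;
- addition of the dipole to C3=C4.

Fallback (directed ortho-metalation and acylation in place of cycloaddition). Setting out from 4, the N-silylation and lithiation of step 3 are repeated to give 5 and then 6. At −78 °C 6 is quenched with commercial N-methoxy-N-methyl-3-phenylpropanamide. Acyl transfer should give 7-methoxy-2,2-dimethyl-6-(3-phenylpropanoyl)-2H-chromen-5-yl N-(tert-butyldimethylsilyl)-N-(propan-2-yl)carbamate F1. Aqueous NH4Cl work-up removes the N-silyl group to give 7-methoxy-2,2-dimethyl-6-(3-phenylpropanoyl)-2H-chromen-5-yl N-(propan-2-yl)carbamate F2. DBU and Et2NH in MeCN, as in step 4, then free the phenol, and the route is rejoined at 18.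

**Step 1.** What may go wrong: condensation at the ring carbon between a hydroxyl and the methoxyl, which is also triply activated, leading to the isomeric pyran fusion; and a second annulation on the remaining hydroxyl.

Fallback (regiochemistry fixed by metalation between two acetal oxygens). Setting out from 1, both hydroxyls are protected with MOMCl and i-Pr2NEt to give 1-methoxy-3,5-bis(methoxymethoxy)benzene F3. n-BuLi in THF at 0 °C should metalate the carbon between the two acetal groups to give [4-methoxy-2,6-bis(methoxymethoxy)phenyl]lithium F4. Addition of 2 at −78 °C gives racemic 1-[4-methoxy-2,6-bis(methoxymethoxy)phenyl]-3-methylbut-2-en-1-ol F5. Methanolic HCl at 40 °C removes both acetals, and the ortho-hydroxy allylic alcohol loses water to an ortho-quinone methide that closes by oxa-6π electrocyclisation. The route is rejoined at 3.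

**Step 3.** What may go wrong: competing deprotonation at C8 (between the methoxyl and O1), addition of n-BuLi to C3=C4, migration of the carbamoyl group to C6 if the anion warms before silylation, and loss of the new silyl group on an acidic work-up.

Fallback (halogen–lithium exchange with oxygen-to-carbon silyl shift in place of deprotonation). Setting out from 3, amine-mediated ortho-bromination (NBS, i-Pr2NH cat., CH2Cl2, 0 °C) gives 6-bromo-7-methoxy-2,2-dimethyl-2H-chromen-5-ol F6. Hexamethyldisilazane in THF at reflux gives [(6-bromo-7-methoxy-2,2-dimethyl-2H-chromen-5-yl)oxy]trimethylsilane F7. n-BuLi at −100 °C exchanges bromine to give [7-methoxy-2,2-dimethyl-5-(trimethylsilyloxy)-2H-chromen-6-yl]lithium F8, which passes silicon from oxygen to carbon to give lithium 7-methoxy-2,2-dimethyl-6-(trimethylsilyl)-2H-chromen-5-olate F9. Tf2O added at low temperature sulfonylates the phenolate, and the route is rejoined at 10.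

**Step 9.** What may go wrong: sluggish hydrogen abstraction from a phenol that is chelated to the ketone and has its two alkoxy groups meta to the hydroxyl, so that little conversion occurs; and attack of water on the electrophilic acylquinone once it has formed.

Fallback (Elbs persulfate oxidation, an ionic para-hydroxylation that never passes through the quinone). Setting out from 18, K2S2O8 in aqueous KOH with pyridine as cosolvent at rt lets the phenolate attack the peroxide oxygen through C8. This gives potassium 5-hydroxy-7-methoxy-2,2-dimethyl-6-(3-phenylpropanoyl)-2H-chromen-8-yl sulfate F10. Brief warming in dilute aqueous HCl under argon hydrolyses the sulfate ester, and the route is rejoined at 20.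

## Further compounds

F1 | step 7 | 7-methoxy-2,2-dimethyl-6-(3-phenylpropanoyl)-2H-chromen-5-yl N-(tert-butyldimethylsilyl)-N-(propan-2-yl)carbamate | COc1cc2OC(C)(C)C=Cc2c(OC(=O)N(C(C)C)[Si](C)(C)C(C)(C)C)c1C(=O)CCc1ccccc1
F2 | step 7 | 7-methoxy-2,2-dimethyl-6-(3-phenylpropanoyl)-2H-chromen-5-yl N-(propan-2-yl)carbamate | COc1cc2OC(C)(C)C=Cc2c(OC(=O)NC(C)C)c1C(=O)CCc1ccccc1
F3 | step 1 | 1-methoxy-3,5-bis(methoxymethoxy)benzene | COCOc1cc(OC)cc(OCOC)c1
F4 | step 1 | [4-methoxy-2,6-bis(methoxymethoxy)phenyl]lithium | [Li]c1c(OCOC)cc(OC)cc1OCOC
F5 | step 1 | 1-[4-methoxy-2,6-bis(methoxymethoxy)phenyl]-3-methylbut-2-en-1-ol (racemic) | COCOc1cc(OC)cc(OCOC)c1C(O)C=C(C)C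
F6 | step 3 | 6-bromo-7-methoxy-2,2-dimethyl-2H-chromen-5-ol | COc1cc2OC(C)(C)C=Cc2c(O)c1Br
F7 | step 3 | [(6-bromo-7-methoxy-2,2-dimethyl-2H-chromen-5-yl)oxy]trimethylsilane | COc1cc2OC(C)(C)C=Cc2c(O[Si](C)(C)C)c1Br
F8 | step 3 | [7-methoxy-2,2-dimethyl-5-(trimethylsilyloxy)-2H-chromen-6-yl]lithium | [Li]c1c(OC)cc2OC(C)(C)C=Cc2c1O[Si](C)(C)C
F9 | step 3 | lithium 7-methoxy-2,2-dimethyl-6-(trimethylsilyl)-2H-chromen-5-olate | [Li+].COc1cc2OC(C)(C)C=Cc2c([O-])c1[Si](C)(C)C
F10 | step 9 | potassium 5-hydroxy-7-methoxy-2,2-dimethyl-6-(3-phenylpropanoyl)-2H-chromen-8-yl sulfate | [K+].COc1c(OS(=O)(=O)[O-])c2OC(C)(C)C=Cc2c(O)c1C(=O)CCc1ccccc1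
A1 | alternative 1 | 3-phenyl-1-(2,4,6-trihydroxyphenyl)propan-1-one | O=C(CCc1ccccc1)c1c(O)cc(O)cc1O
A2 | alternative 1 | 4-hydroxy-6-(2-oxo-4-phenylbutyl)-2H-pyran-2-one | O=C(CCc1ccccc1)CC1=CC(O)=CC(=O)O1
A3 | alternative 1 | methyl 3,5,7-trioxo-9-phenylnonanoate | COC(=O)CC(=O)CC(=O)CC(=O)CCc1ccccc1
A4 | alternative 2 | 7-methoxy-2,2-dimethylchromane-5,8-diol | COc1cc(O)c2CCC(C)(C)Oc2c1O
A5 | alternative 2 | 4-(2,2-dimethyl-3,4-dihydro-2H-pyran-6-yl)-4-hydroxy-3-methoxycyclobut-2-en-1-one | COC1=CC(=O)C1(O)C1=CCCC(C)(C)O1
A6 | alternative 3 | 7-methoxy-2,2-dimethyl-6-(3-phenylpropanoyl)-2H-chromene-5,8-dione (identical with 19) | COC1=C(C(=O)CCc2ccccc2)C(=O)C2=C(OC(C)(C)C=C2)C1=O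
A7 | alternative 3 | 2-[(Z)-3-hydroxy-3-methylbut-1-enyl]-3,5-dimethoxy-6-(3-phenylpropanoyl)cyclohexa-2,5-diene-1,4-dione | COC1=C(C(=O)CCc2ccccc2)C(=O)C(/C=C\C(C)(C)O)=C(OC)C1=O
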